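Every isoprenoid carbon substituent of euchrenone a3 sits next to a phenolic oxygen: C6 beside O5 and C8 beside O7 on ring A, C5' beside O4' on ring B. The route exploits this by disconnecting the C6–C1'' and C8–C1''' prenyl bonds and the C5'–C4''/O4'–C2'' pyran bonds back to tertiary allyl and propargyl ethers on those oxygens. One thermal operation on the (2S)-flavanone carrying 1,1-dimethylallyl ethers at O5 and O7, a 1,1-dimethylpropargyl ether at O4' and a triisopropylsilyl ether at O2' should install both prenyl groups and the chromene ring. The silyl group is put on only after the hydroxide-mediated chalcone condensation and comes off last with buffered fluoride.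

Key step: step 7

Assumption: the quinidine-series bifunctional thiourea is taken to close the pyranone ring in the (2S) sense; should a trial run show the opposite sense, its quinine-series pseudo-enantiomer replaces it with no other change.

Remark: flavanone numbering is used (ring A C5–C8, ring B primed; C1''/C1''' are the prenyl CH2 carbons, C2''–C4'' the pyran carbons). Compounds carrying the tertiary allyl ethers (5, 8, 9, 10) are handled at or below 25 °C and purified on triethylamine-deactivated silica, because these ethers rearrange on warming and ionise with acid.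

Step 1
Reactants: 1 2,4,6-trihydroxyacetophenone; 2 3-chloro-3-methylbut-1-yne
Product: 4 1-[2-hydroxy-4,6-bis(2-methylbut-3-yn-2-yloxy)phenyl]ethanone, via 4-O-mono ether 3 (not isolated)
Conditions: 2 (3 equiv), DBU (3.2 equiv), CuCl2·2H2O (1 mol %), MeCN, −5 °C → 20 °C
Reagents that add atoms: 3-chloro-3-methylbut-1-yne (compound 2), CC(C)(Cl)C#C
Why: Copper-catalysed O-propargylation of phenols with a tertiary propargylic chloride is selective for oxygen over carbon; the free 4-OH reacts first (3) and one of the two chelated ortho hydroxyls second, while the last hydroxyl, now the sole hydrogen-bond donor to the doubly flanked acetyl group, stays free, and the low temperature keeps the ortho-acyl aryl propargyl ether from rearranging.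

Step 2
Reactants: 4 1-[2-hydroxy-4,6-bis(2-methylbut-3-yn-2-yloxy)phenyl]ethanone
Product: 5 1-[2-hydroxy-4,6-bis(2-methylbut-3-en-2-yloxy)phenyl]ethanone
Conditions: H2 (1 atm), Pd/CaCO3 poisoned with Pb(OAc)2, quinoline, EtOAc, 20 °C, stopped at 2 equiv H2
Reagents that add atoms: none
Why: Lindlar-type semi-hydrogenation over lead-poisoned palladium with quinoline stops at the alkene, so both terminal alkynes become vinyl groups while the ketone and the aryl ethers are untouched.

Step 3
Reactants: 6 2,4-dihydroxybenzaldehyde; 2 3-chloro-3-methylbut-1-yne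
Product: 7 2-hydroxy-4-(2-methylbut-3-yn-2-yloxy)benzaldehyde
Conditions: 2 (1.2 equiv), DBU (1.3 equiv), CuCl2·2H2O (1 mol %), MeCN, 0 °C
Reagents that add atoms: 3-chloro-3-methylbut-1-yne (compound 2), CC(C)(Cl)C#C
Why: The same copper-catalysed O-propargylation, selective for the 4-OH because it is the more acidic hydroxyl and is not hydrogen-bonded to the formyl group.

Step 4
Reactants: 5 1-[2-hydroxy-4,6-bis(2-methylbut-3-en-2-yloxy)phenyl]ethanone; 7 2-hydroxy-4-(2-methylbut-3-yn-2-yloxy)benzaldehyde
Product: 8 (E)-1-[2-hydroxy-4,6-bis(2-methylbut-3-en-2-yloxy)phenyl]-3-[2-hydroxy-4-(2-methylbut-3-yn-2-yloxy)phenyl]prop-2-en-1-one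
Conditions: KOH (50% aq., excess), EtOH, 0 °C → 20 °C, Ar, dark; then AcOH to pH 6 at 0 °C
Reagents that add atoms: none
Why: Claisen–Schmidt aldol condensation, in which the methyl ketone enolate adds to the aldehyde and hydroxide is lost by E1cB to give the (E)-enone; it is run on the free salicylaldehyde because an aryl silyl ether would not survive ethanolic hydroxide, and the strongly basic medium holds the product as the open chalcone phenoxide so that ring closure is deferred.

Step 5
Reactants: 8 (E)-1-[2-hydroxy-4,6-bis(2-methylbut-3-en-2-yloxy)phenyl]-3-[2-hydroxy-4-(2-methylbut-3-yn-2-yloxy)phenyl]prop-2-en-1-one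
Product: 9 (E)-1-[2-hydroxy-4,6-bis(2-methylbut-3-en-2-yloxy)phenyl]-3-[4-(2-methylbut-3-yn-2-yloxy)-2-(triisopropylsilyloxy)phenyl]prop-2-en-1-one
Conditions: iPr3SiCl (1.1 equiv), imidazole (2 equiv), DMAP (5 mol %), CH2Cl2, 0 °C → 20 °C
Reagents that add atoms: triisopropylsilyl chloride, CC(C)[Si](Cl)(C(C)C)C(C)C
Why: Silylation of a phenol with a bulky chlorosilane is selective for the ring-B hydroxyl, because the ring-A hydroxyl is locked in a hydrogen bond to the enone carbonyl and so stays free for the ring closure.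

Step 6
Reactants: 9 (E)-1-[2-hydroxy-4,6-bis(2-methylbut-3-en-2-yloxy)phenyl]-3-[4-(2-methylbut-3-yn-2-yloxy)-2-(triisopropylsilyloxy)phenyl]prop-2-en-1-one
Product: 10 (2S)-5,7-bis(2-methylbut-3-en-2-yloxy)-2-[4-(2-methylbut-3-yn-2-yloxy)-2-(triisopropylsilyloxy)phenyl]chroman-4-one
Conditions: N-[3,5-bis(trifluoromethyl)phenyl]-N'-[(9R)-6'-methoxycinchonan-9-yl]thiourea (15 mol %), toluene, 0 °C → 20 °C
Reagents that add atoms: none
Why: Organocatalytic asymmetric intramolecular oxa-Michael addition of a 2'-hydroxychalcone, in which the thiourea hydrogen-bonds the enone carbonyl and the quinuclidine nitrogen deprotonates the chelated phenol, so the ion-paired phenoxide adds to one enantiotopic face of the β-carbon and the catalyst sets C2 as (S); the bulky 6'-alkoxy group twists the enone and puts the equilibrium on the flavanone side.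

Step 7
Reactants: 10 (2S)-5,7-bis(2-methylbut-3-en-2-yloxy)-2-[4-(2-methylbut-3-yn-2-yloxy)-2-(triisopropylsilyloxy)phenyl]chroman-4-one
Product: 15 2'-O-triisopropylsilyl euchrenone a3, via 6-prenyl 7-allyl ether 11 (not isolated), via diprenyl propargyl ether 12 (not isolated), via allenylphenol 13 (not isolated), via vinyl quinone methide 14 (not isolated)
Conditions: degassed o-xylene (0.02 M), Ar, base-washed glass, 110 °C, then 145 °C
Reagents that add atoms: none
Why: Gentle heating first triggers two aromatic Claisen [3,3] shifts: the tertiary allyl ether on O5 passes its CH2 terminus to C6 and, after tautomerisation to the chelated phenol 11, the O7 ether does the same to C8 to give 12, each unit arriving as a normal prenyl group. At the higher temperature the O4' propargyl ether undergoes the slower propargyl Claisen shift to C5' (forming C5'–C4''), the allenyl dienone tautomerises to allenylphenol 13, a [1,5]-hydrogen shift from O4'–H to the central allene carbon gives the (Z)-vinyl ortho-quinone methide 14, and a thermally allowed disrotatory oxa-6π electrocyclisation of this 1-oxatriene closes the six-membered 2H-pyran ring through O4'–C2''. The closest known reactions are the thermal conversion of 1,1-dimethylallyl aryl ethers into ortho-prenylphenols and of aryl 1,1-dimethylpropargyl ethers into 2,2-dimethylchromenes, here run in one flask. No stereocentre is formed; C2 is a spectator and should keep its configuration because the medium is neutral and aprotic and O2' stays silylated, so neither base-induced retro-oxa-Michael opening nor quinone-methide ionisation at C2 is open. On ring A the selectivity needed is C6 for the O5 unit and C8 for the O7 unit: C6 is the only free ortho carbon of O5, whose ether is strained by the peri C4 carbonyl and should move first, after which C8 is the only free ortho carbon left to O7. On ring B the shift must go to C5' and not C3': C3' is walled in by the triisopropylsilyl ether on O2' and by O4', while C5' is unhindered and para to the O2' donor, the site favoured in meta-alkoxy aryl propargyl ethers.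

Step 8
Reactants: 15 2'-O-triisopropylsilyl euchrenone a3
Product: 16 euchrenone a3
Conditions: Bu4NF (1.2 equiv), AcOH (1.5 equiv), THF, 0 °C
Reagents that add atoms: none
Why: Fluoride-mediated cleavage of the aryl silyl ether, with acetic acid protonating the 2'-phenoxide as it forms so that the C2–O1 bond is not opened by retro-oxa-Michael or quinone-methide pathways and the (2S) centre is kept; the prenyl groups and the chromene are inert to these conditions.

Compound list
1 | 2,4,6-trihydroxyacetophenone | CC(=O)c1c(O)cc(O)cc1O | starting material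
2 | 3-chloro-3-methylbut-1-yne | CC(C)(Cl)C#C | starting material
3 | 1-[2,6-dihydroxy-4-(2-methylbut-3-yn-2-yloxy)phenyl]ethanone (4-O-mono ether, not isolated) | CC(=O)c1c(O)cc(OC(C)(C)C#C)cc1O | intermediate
4 | 1-[2-hydroxy-4,6-bis(2-methylbut-3-yn-2-yloxy)phenyl]ethanone | CC(=O)c1c(O)cc(OC(C)(C)C#C)cc1OC(C)(C)C#C | intermediate
5 | 1-[2-hydroxy-4,6-bis(2-methylbut-3-en-2-yloxy)phenyl]ethanone | CC(=O)c1c(O)cc(OC(C)(C)C=C)cc1OC(C)(C)C=C | intermediate
6 | 2,4-dihydroxybenzaldehyde | O=Cc1ccc(O)cc1O | starting material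
7 | 2-hydroxy-4-(2-methylbut-3-yn-2-yloxy)benzaldehyde | O=Cc1ccc(OC(C)(C)C#C)cc1O | intermediate
8 | (E)-1-[2-hydroxy-4,6-bis(2-methylbut-3-en-2-yloxy)phenyl]-3-[2-hydroxy-4-(2-methylbut-3-yn-2-yloxy)phenyl]prop-2-en-1-one | C=CC(C)(C)Oc1cc(O)c(C(=O)/C=C/c2ccc(OC(C)(C)C#C)cc2O)c(OC(C)(C)C=C)c1 | intermediate
9 | (E)-1-[2-hydroxy-4,6-bis(2-methylbut-3-en-2-yloxy)phenyl]-3-[4-(2-methylbut-3-yn-2-yloxy)-2-(triisopropylsilyloxy)phenyl]prop-2-en-1-one | C=CC(C)(C)Oc1cc(O)c(C(=O)/C=C/c2ccc(OC(C)(C)C#C)cc2O[Si](C(C)C)(C(C)C)C(C)C)c(OC(C)(C)C=C)c1 | intermediate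
10 | (2S)-5,7-bis(2-methylbut-3-en-2-yloxy)-2-[4-(2-methylbut-3-yn-2-yloxy)-2-(triisopropylsilyloxy)phenyl]chroman-4-one (key-step precursor) | C=CC(C)(C)Oc1cc2c(c(OC(C)(C)C=C)c1)C(=O)C[C@@H](c1ccc(OC(C)(C)C#C)cc1O[Si](C(C)C)(C(C)C)C(C)C)O2 | intermediate
11 | (2S)-5-hydroxy-6-(3-methylbut-2-enyl)-7-(2-methylbut-3-en-2-yloxy)-2-[4-(2-methylbut-3-yn-2-yloxy)-2-(triisopropylsilyloxy)phenyl]chroman-4-one (not isolated) | CC(C)=CCc1c(OC(C)(C)C=C)cc2c(c1O)C(=O)C[C@@H](c1ccc(OC(C)(C)C#C)cc1O[Si](C(C)C)(C(C)C)C(C)C)O2 | intermediate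
12 | (2S)-5,7-dihydroxy-6,8-bis(3-methylbut-2-enyl)-2-[4-(2-methylbut-3-yn-2-yloxy)-2-(triisopropylsilyloxy)phenyl]chroman-4-one (not isolated) | CC(C)=CCc1c(O)c(CC=C(C)C)c2c(c1O)C(=O)C[C@@H](c1ccc(OC(C)(C)C#C)cc1O[Si](C(C)C)(C(C)C)C(C)C)O2 | intermediate
13 | (2S)-5,7-dihydroxy-2-[4-hydroxy-5-(3-methylbuta-1,2-dienyl)-2-(triisopropylsilyloxy)phenyl]-6,8-bis(3-methylbut-2-enyl)chroman-4-one (not isolated) | CC(C)=CCc1c(O)c(CC=C(C)C)c2c(c1O)C(=O)C[C@@H](c1cc(C=C=C(C)C)c(O)cc1O[Si](C(C)C)(C(C)C)C(C)C)O2 | intermediate
14 | (2S)-5,7-dihydroxy-6,8-bis(3-methylbut-2-enyl)-2-[(3Z)-3-(3-methylbut-2-enylidene)-4-oxo-6-(triisopropylsilyloxy)cyclohexa-1,5-dien-1-yl]chroman-4-one (ring-B ortho-quinone methide, not isolated) | CC(C)=CCc1c(O)c(CC=C(C)C)c2c(c1O)C(=O)C[C@@H](C1=C/C(=C/C=C(C)C)C(=O)C=C1O[Si](C(C)C)(C(C)C)C(C)C)O2 | intermediate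
15 | 2'-O-triisopropylsilyl euchrenone a3, (2S)-2-[2,2-dimethyl-7-(triisopropylsilyloxy)-2H-chromen-6-yl]-5,7-dihydroxy-6,8-bis(3-methylbut-2-enyl)chroman-4-one | CC(C)=CCc1c(O)c(CC=C(C)C)c2c(c1O)C(=O)C[C@@H](c1cc3c(cc1O[Si](C(C)C)(C(C)C)C(C)C)OC(C)(C)C=C3)O2 | intermediate
16 | euchrenone a3, (2S)-5,7-dihydroxy-2-(7-hydroxy-2,2-dimethyl-2H-chromen-6-yl)-6,8-bis(3-methylbut-2-enyl)chroman-4-one | CC(C)=CCc1c(O)c(CC=C(C)C)c2c(c1O)C(=O)C[C@@H](c1cc3c(cc1O)OC(C)(C)C=C3)O2 | target

Total step count: 8. Longest linear sequence: 7 steps (1 → 4 → 5 → 8 → 9 → 10 → 15 → 16); step 3 is the side branch.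

Steps most likely to fail

Step 7. What may go wrong:
- on ring A, migration of the O7 unit to C6 before the O5 unit has moved, which would end in geminal dialkylation or a reverse-prenyl group at C8;
- on ring B, pyran closure towards C3';
- slow erosion of the C2 configuration during the long period at 145 °C.

The fallback sets out from 10 and takes the ring closure out of the thermal cascade. A cationic gold catalyst, [(2-biphenylyl)di-tert-butylphosphine]Au(NCMe)SbF6 (2 mol %, monovalent gold) in CH2Cl2 at 0 °C, should effect the known 6-endo hydroarylation of the aryl propargyl ether at the unhindered, para-activated C5' and give (2S)-2-[2,2-dimethyl-7-(triisopropylsilyloxy)-2H-chromen-6-yl]-5,7-bis(2-methylbut-3-en-2-yloxy)chroman-4-one F1. Heating F1 in toluene at 110 °C then needs only the two allyl Claisen shifts and comes back to the route at 15. The fallback does not remove the ring-A ordering risk, but it lowers the thermal load on C2 and settles the ring-B site by a different mechanism.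

Step 6. What may go wrong: weak facial discrimination with the ortho-silyloxy aryl group, uncatalysed racemic closure running alongside, and loss of enantiomeric purity through reversible ring opening. The fallback sets out from 9 and replaces asymmetric catalysis by resolution. Closure with NaOAc in EtOH at 40 °C should give racemic 5,7-bis(2-methylbut-3-en-2-yloxy)-2-[4-(2-methylbut-3-yn-2-yloxy)-2-(triisopropylsilyloxy)phenyl]chroman-4-one F2. Preparative chromatography on cellulose tris(3,5-dimethylphenylcarbamate) separates it and comes back to the route at 10. The unwanted (2R)-flavanone F3 is returned to F2 by brief treatment with catalytic DBU in toluene and resolved again.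

Step 4. What may go wrong: sluggish condensation because the aldehyde is deactivated as its phenoxide and the ketone is hindered, and premature closure of the chalcone to racemic flavanone during neutralisation. The fallback sets out from 7 and 5 and avoids hydroxide altogether. Aldehyde 7 is silylated (iPr3SiCl, imidazole, CH2Cl2) to 4-(2-methylbut-3-yn-2-yloxy)-2-(triisopropylsilyloxy)benzaldehyde F4. The dianion of 5 (LiN(SiMe3)2, 2.2 equiv, THF, −78 °C) is added to F4 and quenched cold to give the aldol 3-hydroxy-1-[2-hydroxy-4,6-bis(2-methylbut-3-en-2-yloxy)phenyl]-3-[4-(2-methylbut-3-yn-2-yloxy)-2-(triisopropylsilyloxy)phenyl]propan-1-one F5. Mesylation of the carbinol and elimination (MeSO2Cl, Et3N, CH2Cl2, −20 °C → 20 °C) comes back to the route at 9, so step 5 is not needed.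

Further compounds
F1 | step 7 | (2S)-2-[2,2-dimethyl-7-(triisopropylsilyloxy)-2H-chromen-6-yl]-5,7-bis(2-methylbut-3-en-2-yloxy)chroman-4-one | C=CC(C)(C)Oc1cc2c(c(OC(C)(C)C=C)c1)C(=O)C[C@@H](c1cc3c(cc1O[Si](C(C)C)(C(C)C)C(C)C)OC(C)(C)C=C3)O2
F2 | step 6 | racemic 5,7-bis(2-methylbut-3-en-2-yloxy)-2-[4-(2-methylbut-3-yn-2-yloxy)-2-(triisopropylsilyloxy)phenyl]chroman-4-one | C=CC(C)(C)Oc1cc2c(c(OC(C)(C)C=C)c1)C(=O)CC(c1ccc(OC(C)(C)C#C)cc1O[Si](C(C)C)(C(C)C)C(C)C)O2
F3 | step 6 | (2R)-5,7-bis(2-methylbut-3-en-2-yloxy)-2-[4-(2-methylbut-3-yn-2-yloxy)-2-(triisopropylsilyloxy)phenyl]chroman-4-one | C=CC(C)(C)Oc1cc2c(c(OC(C)(C)C=C)c1)C(=O)C[C@H](c1ccc(OC(C)(C)C#C)cc1O[Si](C(C)C)(C(C)C)C(C)C)O2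
F4 | step 4 | 4-(2-methylbut-3-yn-2-yloxy)-2-(triisopropylsilyloxy)benzaldehyde | O=Cc1ccc(OC(C)(C)C#C)cc1O[Si](C(C)C)(C(C)C)C(C)C
F5 | step 4 | racemic 3-hydroxy-1-[2-hydroxy-4,6-bis(2-methylbut-3-en-2-yloxy)phenyl]-3-[4-(2-methylbut-3-yn-2-yloxy)-2-(triisopropylsilyloxy)phenyl]propan-1-one | C=CC(C)(C)Oc1cc(O)c(C(=O)CC(O)c2ccc(OC(C)(C)C#C)cc2O[Si](C(C)C)(C(C)C)C(C)C)c(OC(C)(C)C=C)c1
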